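The route rests on opening the O–C3 bond of the oxepane (C2, C1, C14, C15, C16, O, C3) that is fused to cyclohexenone ring A. Its hindered tertiary ether carbon C3 is built as an all-carbon quaternary centre of a cis-decalin, and oxygen is inserted last: Baeyer–Villiger oxidation of the C16 ketone shifts C3 onto oxygen with retention, which creates the seven-membered ring and the C3–O stereocentre in one operation. The precursor is a cis-fused decalin enedione with the C16 ketone next to quaternary C3, the C13 enone in ring A, and the C2, C4 and C9 oxygens held as silyl ethers.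

Key step: step 14

Remarks on the chemistry:
- Atom numbers are those of the target skeleton (C1 to C16) in every intermediate.
- In the key-step substrate the C2, C4 and C9 oxygens are silyl ethers, not benzyl-type ethers. Silyloxy groups withdraw least from the migrating carbon C3, offer no benzylic C–H to the allylic oxidation that installs the C13 ketone, and all come off in one fluoride treatment.
- Assumption: the C13 carbinol carbon made in step 15 and the hemiacetal carbons (C16 in step 15; C9 in steps 18, 20 and 21) are temporary centres. C13 is drawn as the epimer expected from hydride attack on the ring A face away from ring B, and either epimer serves. The hemiacetal carbons are left undefined (anomer mixtures).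
- Assumption: (E)-3-methylpent-2-en-4-yn-1-ol is taken as a commercial starting material.

Step 1
Reactants: 1 2-methylcyclohexane-1,3-dione; 2 benzyl chloromethyl ether
Product: 3 2-[(benzyloxy)methyl]-2-methylcyclohexane-1,3-dione
Conditions: LiN(SiMe3)2, THF–toluene, −78 → 0 °C
Reagents that add atoms: benzyl chloromethyl ether (2), ClCOCc1ccccc1
Why: Enolate C-alkylation of a cyclic 1,3-dione with an SN2-reactive α-chloro ether, run on the aggregated lithium enolate in a weakly polar medium to favour attack through carbon and create the quaternary carbon that becomes C3 (any enol ether formed on oxygen is hydrolysed back to 1 on acidic work-up and recycled).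

Step 2
Reactants: 3 2-[(benzyloxy)methyl]-2-methylcyclohexane-1,3-dione
Product: 4 (2S,3S)-2-[(benzyloxy)methyl]-3-hydroxy-2-methylcyclohexan-1-one
Conditions: (R)-2-methyl-CBS-oxazaborolidine (20 mol%), BH3·SMe2 (0.6 equiv), THF, −40 °C
Reagents that add atoms: none
Why: Corey–Bakshi–Shibata reduction used as a desymmetrisation: the catalyst delivers hydride to one enantiotopic carbonyl to give the (S) carbinol (future C16, a temporary centre) and hydride enters anti to the larger CH2OBn group, so the quaternary carbon (future C3) is fixed as (S) with OH cis to CH2OBn.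

Step 3
Reactants: 4 (2S,3S)-2-[(benzyloxy)methyl]-3-hydroxy-2-methylcyclohexan-1-one
Product: 5 (2S,3S)-2-[(benzyloxy)methyl]-2-methyl-3-(triethylsilyloxy)cyclohexan-1-one
Conditions: Et3SiCl, imidazole, DMF, 0 °C → rt
Reagents that add atoms: chlorotriethylsilane, CC[Si](Cl)(CC)CC
Why: Silyl ether formation under weakly basic conditions that do not provoke retro-aldol cleavage; the triethylsilyl group is chosen because mild acid removes it later in the presence of TBS and TIPS ethers.

Step 4
Reactants: 5 (2S,3S)-2-[(benzyloxy)methyl]-2-methyl-3-(triethylsilyloxy)cyclohexan-1-one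
Product: 7 (5S,6S)-6-[(benzyloxy)methyl]-6-methyl-5-(triethylsilyloxy)cyclohex-2-en-1-one, via trimethylsilyl enol ether 6 (not isolated)
Conditions: LiN(i-Pr)2, Me3SiCl, THF, −78 °C; then Pd(OAc)2, MeCN, rt
Reagents that add atoms: chlorotrimethylsilane (silicon kept only in 6), C[Si](C)(C)Cl
Why: Ito–Saegusa dehydrogenation; the ketone can enolise only towards its CH2 side because the other α-carbon is quaternary, so a single silyl enol ether and a single enone (C2 carbonyl, C1=C14) result.

Step 5
Reactants: 8 (E)-3-methylpent-2-en-4-yn-1-ol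
Product: 9 (E)-triisopropyl[(3-methylpent-2-en-4-yn-1-yl)oxy]silane
Conditions: i-Pr3SiCl, imidazole, DMF, rt
Reagents that add atoms: chlorotriisopropylsilane, CC(C)[Si](Cl)(C(C)C)C(C)C
Why: Silylation of the primary alcohol; the bulky TIPS ether resists the Lewis acid, the dissolving metal and the mild acid used before the global desilylation of step 17.

Step 6
Reactants: 9 (E)-triisopropyl[(3-methylpent-2-en-4-yn-1-yl)oxy]silane
Product: 10 (E)-triisopropyl[(3-methylpenta-2,4-dien-1-yl)oxy]silane
Conditions: H2 (1 atm), Pd/CaCO3 poisoned with Pb(OAc)2, quinoline, hexane, rt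
Reagents that add atoms: none
Why: Lindlar semi-hydrogenation converts the terminal alkyne into a vinyl group and leaves the trisubstituted (E)-olefin alone, giving a diene whose CH2OTIPS group sits on the outside of the s-cis form.

Step 7
Reactants: 7 (5S,6S)-6-[(benzyloxy)methyl]-6-methyl-5-(triethylsilyloxy)cyclohex-2-en-1-one; 10 (E)-triisopropyl[(3-methylpenta-2,4-dien-1-yl)oxy]silane
Product: 11 cis-octalone cycloadduct (C2 ketone, C3 with CH3 and CH2OBn, C16–OSiEt3, C11=C12, C10–CH2OTIPS; H1, H10 and H14 cis)
Conditions: EtAlCl2 (30 mol%), CH2Cl2–toluene, −40 → 0 °C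
Reagents that add atoms: none
Why: Lewis acid-promoted Diels–Alder reaction: the diene adds endo to the enone face anti to the C16 silyloxy group and the pseudo-axial CH2OBn on C3, which makes H1, H10 and H14 cis and places ring A on the C3-methyl face, while the terminal CH2OTIPS substituent directs its own carbon C10 to the α-carbon C1 and the unsubstituted terminus C13 to the β-carbon C14, as 1-substituted and 1,2-dialkyl dienes do.

Step 8
Reactants: 11 cis-octalone cycloadduct
Product: 12 diol (C2–OH trans to C10 and cis to C4; free C4–OH)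
Conditions: Li, liquid NH3, THF, t-BuOH, −78 °C; then NH4Cl
Reagents that add atoms: none
Why: Dissolving-metal reduction: the ketone is reduced through its ketyl to the thermodynamically preferred equatorial C2 alcohol, the epimer that hydride reagents would not favour because the axial C13 methylene blocks the ring A face, and the benzyl ether is cleaved in the same operation, with a cold quench so that the silyl groups do not migrate.

Step 9
Reactants: 12 diol
Product: 13 bis-TBS ether (C2–OTBS, C4–OTBS, C16–OSiEt3, C9–OTIPS)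
Conditions: t-BuMe2SiOTf, 2,6-lutidine, CH2Cl2, 0 °C
Reagents that add atoms: tert-butyldimethylsilyl trifluoromethanesulfonate, CC(C)(C)[Si](C)(C)OS(=O)(=O)C(F)(F)F
Why: Silylation of both hydroxyls with the silyl triflate, which is reactive enough for the hindered secondary C2 alcohol; silyl ethers are chosen for C2–O and C4–O because they withdraw least from C3 in step 14 and carry no benzylic hydrogens into step 13.

Step 10
Reactants: 13 bis-TBS ether
Product: 14 C16 alcohol
Conditions: PPTS (10 mol%), MeOH–CH2Cl2, 0 °C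
Reagents that add atoms: none
Why: Acid-catalysed methanolysis removes the triethylsilyl ether far faster than the hindered TBS ethers and the TIPS ether, freeing only C16–OH.

Step 11
Reactants: 14 C16 alcohol
Product: 15 C16 ketone (cis-decalin, C15 still CH2)
Conditions: Dess–Martin periodinane, NaHCO3, CH2Cl2, rt
Reagents that add atoms: none
Why: Dess–Martin oxidation of the secondary alcohol gives the C16 ketone under buffered, non-epimerising conditions.

Step 12
Reactants: 15 C16 ketone; 16 iodomethane
Product: 17 C15-methyl ketone (C15–CH3 cis to H14, trans to C13)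
Conditions: LiN(i-Pr)2, THF, −78 °C; then MeI, −78 → −40 °C
Reagents that add atoms: iodomethane (16), CI
Why: Kinetic enolate alkylation: enolisation is possible only towards C15 because C3 is quaternary, and iodomethane enters anti to the neighbouring C14–C13 bond on the convex face (the usual 2,3-trans outcome for a 3-substituted cyclohexanone enolate), which sets C15 with its methyl cis to H14.

Step 13
Reactants: 17 C15-methyl ketone
Product: 18 cis-decalin enedione with quaternary C3 (C13 enone, C16 ketone; C2–OTBS, C4–OTBS, C9–OTIPS)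
Conditions: Rh2(cap)4 (1 mol%, cap = caprolactamate), 70% aqueous t-BuOOH, 1,2-dichloroethane, 40 °C
Reagents that add atoms: tert-butyl hydroperoxide, CC(C)(C)OO
Why: Allylic C–H oxidation by tert-butylperoxyl radicals: as with 1-methylcyclohexenes and Δ5-steroids the methylene next to the CH= carbon (C13) is oxidised to the β-methyl enone while the hindered methine C10 next to the fully substituted C11 is left, and no benzylic C–H competes because every hydroxyl is a silyl ether.

Step 14
Reactants: 18 cis-decalin enedione with quaternary C3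
Product: 19 oxepanone fused to the cyclohexenone (lactone C16(=O)–O–C3)
Conditions: mCPBA (3 equiv), NaHCO3, CH2Cl2, 0 °C → rt
Reagents that add atoms: 3-chloroperoxybenzoic acid, OOC(=O)c1cccc(Cl)c1
Why: The peracid adds to the saturated C16 carbonyl to give the Criegee adduct, and the C16–C3 bond that lies antiperiplanar to the O–O bond shifts to oxygen as 3-chlorobenzoate departs. This is a Baeyer–Villiger ring expansion whose closest precedent is the oxidation of 2,2-disubstituted (α-quaternary) cyclohexanones to ε-lactones with migration of the more substituted carbon. The oxepan-2-one (C2, C1, C14, C15, C16, O, C3) is not closed by a cyclisation but arises from ring B by this one-atom expansion, a 1,2-shift from carbon to oxygen within the existing ring. The tertiary C3–O stereocentre is governed by the quaternary centre already present, because the concerted shift keeps the configuration of the migrating carbon. The step needs C3 to migrate in preference to C15 and the peracid to attack only the saturated ketone: C3 is fully substituted and its two β-oxygens are silyl ethers, the least withdrawing choice, C15 is secondary and is further deactivated through C14 by the C13 carbonyl, and the enone is inert on this time scale since conjugation lowers the reactivity of its carbonyl and its olefin is electron-poor. The NaHCO3 buffer keeps C15 from epimerising and the silyl ethers in place.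

Step 15
Reactants: 19 oxepanone fused to the cyclohexenone
Product: 21 bis-acetate (C16 acetoxy acetal as anomer mixture; C13–OAc), via bis(diisobutylaluminium) alkoxide 20 (not isolated)
Conditions: i-Bu2AlH (3.5 equiv), CH2Cl2, −78 °C; then pyridine, DMAP, Ac2O, −78 → 0 °C
Reagents that add atoms: acetic anhydride, CC(=O)OC(C)=O; diisobutylaluminium hydride (aluminium kept only in 20), CC(C)C[AlH]CC(C)C
Why: Reductive acetylation of a lactone: hydride adds once to the lactone and in 1,2-fashion to the enone, and the aluminium hemiacetal and the allylic alkoxide are acetylated in the cold before the seven-membered hemiacetal can open, the new C13 centre being temporary.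

Step 16
Reactants: 21 bis-acetate
Product: 22 oxepane (C16 now CH2; C13–OAc; three silyl ethers intact)
Conditions: Et3SiH, BF3·OEt2, CH2Cl2, −78 °C
Reagents that add atoms: none
Why: Ionic hydrogenation of an acetoxy acetal: BF3 ionises the anomeric acetate to the seven-membered oxocarbenium ion, which takes hydride from the silane to give the oxepane, while the allylic acetate and the silyl ethers do not ionise at −78 °C.

Step 17
Reactants: 22 oxepane
Product: 23 triol (C2–OH, C4–OH, C9–OH; C13–OAc)
Conditions: HF·pyridine, pyridine, THF, 0 °C → rt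
Reagents that add atoms: none
Why: Fluoride cleavage of the two TBS ethers and the TIPS ether under slightly acidic conditions that leave the allylic acetate and the oxepane untouched.

Step 18
Reactants: 23 triol
Product: 25 γ-lactone aldehyde (C2–O–C9(=O) lactone; C4 aldehyde on C3; C13–OAc), via C9 lactol 24 (not isolated)
Conditions: TEMPO (20 mol%), PhI(OAc)2 (3.5 equiv), CH2Cl2, rt
Reagents that add atoms: none
Why: Oxoammonium (TEMPO) oxidation, selective for primary alcohols: the C9 aldehyde is captured at once by the C2 hydroxyl as the five-membered lactol and oxidised on to the γ-lactone, and the neopentyl C4 alcohol gives the aldehyde, which has no α-hydrogen.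

Step 19
Reactants: 25 γ-lactone aldehyde; 26 allyltributylstannane
Product: 27 (4S)-homoallylic alcohol (C4H(OH)–CH2–CH=CH2 on C3)
Conditions: MgBr2·OEt2 (3 equiv), CH2Cl2, −78 → −20 °C
Reagents that add atoms: allyltributylstannane (26), C=CC[Sn](CCCC)(CCCC)CCCC
Why: Chelation-controlled allylstannane addition: magnesium bridges the aldehyde oxygen and the α-ether oxygen of the oxepane, and the allyl group comes in on the chelate face that carries the C3 methyl, not C2, giving the (4S) alcohol, while lactone and acetate are inert to the stannane.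

Step 20
Reactants: 27 (4S)-homoallylic alcohol
Product: 28 lactol triol (C9 lactol as anomer mixture, C4–OH, C13–OH)
Conditions: i-Bu2AlH (6 equiv), CH2Cl2, −78 °C; aqueous KNaC4H4O6
Reagents that add atoms: none
Why: Partial reduction of the γ-lactone to the five-membered lactol, whose aluminium hemiacetal is stable at −78 °C, with reductive removal of the C13 acetate in the same operation.

Step 21
Reactants: 28 lactol triol
Product: 29 triacetate (anomeric C9–OAc, C4–OAc, C13–OAc)
Conditions: Ac2O, pyridine, DMAP, CH2Cl2, 0 °C → rt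
Reagents that add atoms: acetic anhydride, CC(=O)OC(C)=O
Why: Acetylation of the lactol and of the C4 and C13 hydroxyls supplies the anomeric leaving group and keeps the C4 hydroxyl from closing a bicyclic acetal onto C9.

Step 22
Reactants: 29 triacetate; 30 trimethyl(2-methylallyl)silane
Product: 31 (9R)-C9-(2-methylallyl)tetrahydrofuran (2,9-cis; C4–OAc with allyl chain; C13–OAc)
Conditions: BF3·OEt2, CH2Cl2, −78 °C
Reagents that add atoms: trimethyl(2-methylallyl)silane (30), C=C(C)C[Si](C)(C)C
Why: Hosomi–Sakurai allylation of a cyclic oxocarbenium ion: the C9 cation of the tetrahydrofuran, cis-fused to ring A, is attacked on its convex face anti to the C10–C11 bond, so the new C9–C8 bond lies cis to C3 across the ring oxygen (2,9-cis, 9R).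

Step 23
Reactants: 31 (9R)-C9-(2-methylallyl)tetrahydrofuran
Product: 32 (6Z)-oxonene (C6=C7 with C7–CH3; C4–OAc; C13–OAc)
Conditions: second-generation Grubbs catalyst RuCl2(=CHPh)(PCy3)(H2IMes) (15 mol%), toluene (0.002 M), 80 °C
Reagents that add atoms: none
Why: Ring-closing metathesis between the monosubstituted and the 1,1-disubstituted olefin gives the trisubstituted C6=C7 bond, necessarily Z in the nine-membered oxonene, the 2,9-cis tetrahydrofuran and quaternary C3 holding both chains on one face.

Step 24
Reactants: 32 (6Z)-oxonene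
Product: 33 (6R,7S)-6,7-diol
Conditions: OsO4 (5 mol%), N-methylmorpholine N-oxide, acetone–H2O, rt
Reagents that add atoms: osmium tetroxide, O=[Os](=O)(=O)=O; N-methylmorpholine N-oxide, C[N+]1([O-])CCOCC1
Why: Upjohn syn-dihydroxylation on the exposed outer face of the strained medium-ring Z-olefin sets the tertiary carbinol C7 as (S) (C6 is formed as R and is inverted next), and the ring A olefin, hindered and deactivated by its allylic acetate, is not touched.

Step 25
Reactants: 33 (6R,7S)-6,7-diol
Product: 34 C6 ketone with (7S) tertiary alcohol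
Conditions: IBX, DMSO, rt
Reagents that add atoms: none
Why: IBX oxidation converts the secondary C6 alcohol of the glycol into the ketone without C–C cleavage and cannot oxidise the tertiary C7 alcohol.

Step 26
Reactants: 34 C6 ketone
Product: 35 tetraol ((4S)-OH, (6S)-OH, (7S)-OH, C13–OH)
Conditions: i-Bu2AlH (8 equiv), CH2Cl2, −78 °C; aqueous KNaC4H4O6
Reagents that add atoms: none
Why: Hydride reduction of the α-hydroxy ketone from the same outer face that osmium used places the new C6 hydroxyl on the inner face, which inverts C6 to (S), and the excess hydride removes the C4 and C13 acetates.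

Step 27
Reactants: 35 tetraol
Product: 36 enone triol (C13 ketone conjugated with C11=C12; 4,6,7-triol)
Conditions: MnO2, CH2Cl2, rt
Reagents that add atoms: none
Why: MnO2 oxidises only the allylic C13 alcohol, restoring the ring A enone in the presence of two saturated secondary alcohols and the tertiary one.

Step 28
Reactants: 36 enone triol
Product: 37 CNP0212231.3 (4,6-diacetate, free C7–OH)
Conditions: Ac2O, pyridine, DMAP (10 mol%), CH2Cl2, 0 °C → rt
Reagents that add atoms: acetic anhydride, CC(=O)OC(C)=O
Why: Acetylation esterifies the secondary C4 and C6 alcohols while the tertiary C7 alcohol does not react, giving the target.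

Compound list
1 | 2-methylcyclohexane-1,3-dione | CC1C(=O)CCCC1=O | starting material
2 | benzyl chloromethyl ether | ClCOCc1ccccc1 | starting material
3 | 2-[(benzyloxy)methyl]-2-methylcyclohexane-1,3-dione | CC1(COCc2ccccc2)C(=O)CCCC1=O | intermediate
4 | (2S,3S)-2-[(benzyloxy)methyl]-3-hydroxy-2-methylcyclohexan-1-one (OH cis to CH2OBn) | O=C1CCC[C@H](O)[C@]1(C)COCc2ccccc2 | intermediate
5 | (2S,3S)-2-[(benzyloxy)methyl]-2-methyl-3-(triethylsilyloxy)cyclohexan-1-one | O=C1CCC[C@H](O[Si](CC)(CC)CC)[C@]1(C)COCc2ccccc2 | intermediate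
6 | trimethylsilyl enol ether of 5 (C2–OSiMe3, C1=C2) | C[Si](C)(C)OC1=CCC[C@H](O[Si](CC)(CC)CC)[C@]1(C)COCc2ccccc2 | intermediate (not isolated)
7 | (5S,6S)-6-[(benzyloxy)methyl]-6-methyl-5-(triethylsilyloxy)cyclohex-2-en-1-one | O=C1C=CC[C@H](O[Si](CC)(CC)CC)[C@]1(C)COCc2ccccc2 | intermediate
8 | (E)-3-methylpent-2-en-4-yn-1-ol | C#C/C(C)=C/CO | starting material
9 | (E)-triisopropyl[(3-methylpent-2-en-4-yn-1-yl)oxy]silane | C#C/C(C)=C/CO[Si](C(C)C)(C(C)C)C(C)C | intermediate
10 | (E)-triisopropyl[(3-methylpenta-2,4-dien-1-yl)oxy]silane | C=C/C(C)=C/CO[Si](C(C)C)(C(C)C)C(C)C | intermediate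
11 | cis-octalone cycloadduct: C2 ketone; C3 with CH3 and CH2OBn; C16–OSiEt3; C11=C12 with C11–CH3; C10–CH2OTIPS; H1, H10, H14 cis; ring A on the C3–CH3 face, anti to C16–O and C4 | O=C3[C@@H]4[C@@H](CC=C(C)[C@@H]4CO[Si](C(C)C)(C(C)C)C(C)C)C[C@H](O[Si](CC)(CC)CC)[C@]3(C)COCc1ccccc1 | intermediate
12 | diol: as 11 with C2–OH (trans to C10, cis to C4) and free C4–OH | O[C@@H]3[C@@H]4[C@@H](CC=C(C)[C@@H]4CO[Si](C(C)C)(C(C)C)C(C)C)C[C@H](O[Si](CC)(CC)CC)[C@]3(C)CO | intermediate
13 | bis-TBS ether: C2–OTBS, C4–OTBS, C16–OSiEt3, C9–OTIPS | CC(C)(C)[Si](C)(C)O[C@@H]3[C@@H]4[C@@H](CC=C(C)[C@@H]4CO[Si](C(C)C)(C(C)C)C(C)C)C[C@H](O[Si](CC)(CC)CC)[C@]3(C)CO[Si](C)(C)C(C)(C)C | intermediate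
14 | C16 alcohol: as 13 with free C16–OH | CC(C)(C)[Si](C)(C)O[C@@H]3[C@@H]4[C@@H](CC=C(C)[C@@H]4CO[Si](C(C)C)(C(C)C)C(C)C)C[C@H](O)[C@]3(C)CO[Si](C)(C)C(C)(C)C | intermediate
15 | C16 ketone (cis-decalin, C15 H2) | CC(C)(C)[Si](C)(C)O[C@@H]3[C@@H]4[C@@H](CC=C(C)[C@@H]4CO[Si](C(C)C)(C(C)C)C(C)C)CC(=O)[C@]3(C)CO[Si](C)(C)C(C)(C)C | intermediate
16 | iodomethane | CI | starting material
17 | C15-methyl ketone (C15–CH3 cis to H14, trans to C13) | CC(C)(C)[Si](C)(C)O[C@@H]3[C@@H]4[C@@H](CC=C(C)[C@@H]4CO[Si](C(C)C)(C(C)C)C(C)C)[C@H](C)C(=O)[C@]3(C)CO[Si](C)(C)C(C)(C)C | intermediate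
18 | cis-decalin enedione with quaternary C3 (C13 enone, C16 ketone; C2–OTBS, C4–OTBS, C9–OTIPS) | CC(C)(C)[Si](C)(C)O[C@@H]3[C@@H]4[C@@H](C(=O)C=C(C)[C@@H]4CO[Si](C(C)C)(C(C)C)C(C)C)[C@H](C)C(=O)[C@]3(C)CO[Si](C)(C)C(C)(C)C | intermediate
19 | oxepanone fused to the cyclohexenone (lactone C16(=O)–O–C3, C3 configuration retained) | CC(C)(C)[Si](C)(C)O[C@@H]3[C@@H]4[C@@H](C(=O)C=C(C)[C@@H]4CO[Si](C(C)C)(C(C)C)C(C)C)[C@H](C)C(=O)O[C@]3(C)CO[Si](C)(C)C(C)(C)C | intermediate
20 | bis(diisobutylaluminium) alkoxide: C13–OAl(i-Bu)2 and C16 hemiacetal OAl(i-Bu)2 | CC(C)(C)[Si](C)(C)O[C@@H]3[C@@H]4[C@@H]([C@H](O[Al](CC(C)C)CC(C)C)C=C(C)[C@@H]4CO[Si](C(C)C)(C(C)C)C(C)C)[C@H](C)C(O[Al](CC(C)C)CC(C)C)O[C@]3(C)CO[Si](C)(C)C(C)(C)C | intermediate (not isolated)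
21 | bis-acetate: C16 acetoxy acetal (anomer mixture) and C13–OAc | CC(C)(C)[Si](C)(C)O[C@@H]3[C@@H]4[C@@H]([C@H](OC(C)=O)C=C(C)[C@@H]4CO[Si](C(C)C)(C(C)C)C(C)C)[C@H](C)C(OC(C)=O)O[C@]3(C)CO[Si](C)(C)C(C)(C)C | intermediate
22 | oxepane (C16 H2) with C13–OAc, C2–OTBS, C4–OTBS, C9–OTIPS | CC(C)(C)[Si](C)(C)O[C@@H]3[C@@H]4[C@@H]([C@H](OC(C)=O)C=C(C)[C@@H]4CO[Si](C(C)C)(C(C)C)C(C)C)[C@H](C)CO[C@]3(C)CO[Si](C)(C)C(C)(C)C | intermediate
23 | triol: C2–OH, C4–OH, C9–OH; C13–OAc | O[C@@H]3[C@@H]4[C@@H]([C@H](OC(C)=O)C=C(C)[C@@H]4CO)[C@H](C)CO[C@]3(C)CO | intermediate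
24 | C9 lactol (C2–O–C9H–OH), C4–OH free | OC2O[C@@H]3[C@@H]4[C@@H]([C@H](OC(C)=O)C=C(C)[C@@H]42)[C@H](C)CO[C@]3(C)CO | intermediate (not isolated)
25 | γ-lactone aldehyde: C2–O–C9(=O); C4 aldehyde on C3; C13–OAc | O=C2O[C@@H]3[C@@H]4[C@@H]([C@H](OC(C)=O)C=C(C)[C@@H]42)[C@H](C)CO[C@]3(C)C=O | intermediate
26 | allyltributylstannane | C=CC[Sn](CCCC)(CCCC)CCCC | starting material
27 | (4S)-homoallylic alcohol: C4H(OH)–CH2–CH=CH2 on C3; γ-lactone; C13–OAc | O=C2O[C@@H]3[C@@H]4[C@@H]([C@H](OC(C)=O)C=C(C)[C@@H]42)[C@H](C)CO[C@]3(C)[C@@H](O)CC=C | intermediate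
28 | lactol triol: C9 lactol (anomer mixture), C4–OH, C13–OH | OC2O[C@@H]3[C@@H]4[C@@H]([C@H](O)C=C(C)[C@@H]42)[C@H](C)CO[C@]3(C)[C@@H](O)CC=C | intermediate
29 | triacetate: anomeric C9–OAc, C4–OAc, C13–OAc | CC(=O)OC2O[C@@H]3[C@@H]4[C@@H]([C@H](OC(C)=O)C=C(C)[C@@H]42)[C@H](C)CO[C@]3(C)[C@@H](OC(C)=O)CC=C | intermediate
30 | trimethyl(2-methylallyl)silane | C=C(C)C[Si](C)(C)C | starting material
31 | (9R)-C9-(2-methylallyl)tetrahydrofuran, 2,9-cis; C4–OAc with allyl chain; C13–OAc | C=C(C)C[C@H]2O[C@@H]3[C@@H]4[C@@H]([C@H](OC(C)=O)C=C(C)[C@@H]42)[C@H](C)CO[C@]3(C)[C@@H](OC(C)=O)CC=C | intermediate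
32 | (6Z)-oxonene: C6=C7 with C7–CH3; C4–OAc; C13–OAc | CC(=O)O[C@H]1C/C=C(C)\C[C@H]2O[C@@H]3[C@@H]4[C@@H]([C@H](OC(C)=O)C=C(C)[C@@H]42)[C@H](C)CO[C@]13C | intermediate
33 | (6R,7S)-6,7-diol; C4–OAc; C13–OAc | CC(=O)O[C@H]1C[C@@H](O)[C@@](C)(O)C[C@H]2O[C@@H]3[C@@H]4[C@@H]([C@H](OC(C)=O)C=C(C)[C@@H]42)[C@H](C)CO[C@]13C | intermediate
34 | C6 ketone with (7S) tertiary alcohol; C4–OAc; C13–OAc | CC(=O)O[C@H]1CC(=O)[C@@](C)(O)C[C@H]2O[C@@H]3[C@@H]4[C@@H]([C@H](OC(C)=O)C=C(C)[C@@H]42)[C@H](C)CO[C@]13C | intermediate
35 | tetraol: (4S)-OH, (6S)-OH, (7S)-OH, C13–OH | O[C@H]1C[C@H](O)[C@@](C)(O)C[C@H]2O[C@@H]3[C@@H]4[C@@H]([C@H](O)C=C(C)[C@@H]42)[C@H](C)CO[C@]13C | intermediate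
36 | enone triol: C13 ketone with C11=C12; 4,6,7-triol | O[C@H]1C[C@H](O)[C@@](C)(O)C[C@H]2O[C@@H]3[C@@H]4[C@@H](C(=O)C=C(C)[C@@H]42)[C@H](C)CO[C@]13C | intermediate
37 | CNP0212231.3 (4,6-diacetoxy-7-hydroxy enone) | CC(=O)O[C@H]1C[C@H](OC(C)=O)[C@@](C)(O)C[C@H]2O[C@@H]3[C@@H]4[C@@H](C(=O)C=C(C)[C@@H]42)[C@H](C)CO[C@]13C | target

Total step count: 28. Longest linear sequence: 26 steps (steps 1–4 and 7–28, from 1 to 37); the diene branch (steps 5 and 6) joins in step 7.

Steps most likely to fail

Step 14. The 1,2-shift may lose its regiocontrol, with C15 migrating in competition with C3, or the hindered ketone may react so slowly that C15 epimerises under the conditions. The fallback changes the order of events so that C3 competes only with a methylene group. From ketone 15, Baeyer–Villiger oxidation with bis(trimethylsilyl) peroxide and catalytic Me3SiOTf (CH2Cl2, −40 °C), a peroxide system that leaves isolated olefins alone, should give the C15-unsubstituted oxepanone F1. Deprotonation with LiN(i-Pr)2 and methylation with iodomethane 16, anti to the C14–C13 bond, should give the C15-methyl oxepanone F2. Allylic oxidation of F2 under the conditions of step 13 then rejoins the route at lactone 19.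

Step 7. Regiocontrol may be lost, since the C11 methyl group directs against the terminal CH2OTIPS group, or the cycloaddition to the hindered enone may be slow enough for the diene to polymerise. The fallback uses a diene whose orientation is fixed by a 2-silyloxy group. From silyl ether 9, catalytic hydration of the alkyne (Ph3PAuNTf2, MeOH–H2O) should give methyl ketone F3, and t-BuMe2SiOTf with Et3N converts it into the 2-silyloxy diene F4. Cycloaddition of F4 with enone 7 (toluene, 110 °C) should give the silyl enol ether adduct F5 with C13 bonded to C14. CsF and PhNTf2 turn F5 into the enol triflate F6, and reduction of F6 with Pd(OAc)2, PPh3, HCO2H and Bu3N removes the triflate and rejoins the route at cycloadduct 11.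

Step 1. Alkylation may take place on oxygen in place of carbon. The fallback forms the C–C bond by aldol addition and benzylates afterwards under acid. From dione 1, aqueous formaldehyde with catalytic Et3N should give 2-(hydroxymethyl)-2-methylcyclohexane-1,3-dione F7. Benzyl 2,2,2-trichloroacetimidate with catalytic TfOH converts F7 into dione 3 without exposing the β-hydroxy dione to base.

Further compounds
F1 | step 14 | C15-unsubstituted oxepanone (lactone C16(=O)–O–C3, C11=C12 olefin intact) | CC(C)(C)[Si](C)(C)O[C@@H]3[C@@H]4[C@@H](CC=C(C)[C@@H]4CO[Si](C(C)C)(C(C)C)C(C)C)CC(=O)O[C@]3(C)CO[Si](C)(C)C(C)(C)C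
F2 | step 14 | C15-methyl oxepanone lacking the C13 ketone | CC(C)(C)[Si](C)(C)O[C@@H]3[C@@H]4[C@@H](CC=C(C)[C@@H]4CO[Si](C(C)C)(C(C)C)C(C)C)[C@H](C)C(=O)O[C@]3(C)CO[Si](C)(C)C(C)(C)C
F3 | step 7 | (E)-3-methyl-5-(triisopropylsilyloxy)pent-3-en-2-one | CC(=O)/C(C)=C/CO[Si](C(C)C)(C(C)C)C(C)C
F4 | step 7 | (E)-2-(tert-butyldimethylsilyloxy)-3-methyl-5-(triisopropylsilyloxy)penta-1,3-diene | C=C(O[Si](C)(C)C(C)(C)C)/C(C)=C/CO[Si](C(C)C)(C(C)C)C(C)C
F5 | step 7 | silyl enol ether cycloadduct (C12–OTBS, C11=C12; otherwise as 11) | O=C3[C@@H]4[C@@H](CC(O[Si](C)(C)C(C)(C)C)=C(C)[C@@H]4CO[Si](C(C)C)(C(C)C)C(C)C)C[C@H](O[Si](CC)(CC)CC)[C@]3(C)COCc1ccccc1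
F6 | step 7 | enol triflate (C12–OTf, C11=C12; otherwise as 11) | O=C3[C@@H]4[C@@H](CC(OS(=O)(=O)C(F)(F)F)=C(C)[C@@H]4CO[Si](C(C)C)(C(C)C)C(C)C)C[C@H](O[Si](CC)(CC)CC)[C@]3(C)COCc1ccccc1
F7 | step 1 | 2-(hydroxymethyl)-2-methylcyclohexane-1,3-dione | CC1(CO)C(=O)CCCC1=O
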